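The readings were computed for an exercise; scatter was added.

My invariant was the sum of reagent and target in moles, which I took to stay at the reagent charge, and I tested that first on the ochre run.

common to all: starting material 0.10 M; free catalyst 4.5 mM; second catalyst 1.5 mM

| flask | reagent | added ligand | remark | time |
|---|---|---|---|---|
| ochre | 0.065 M | 1 mM | run made earlier |  |
| blue | 0.098 M | 1 mM | run made earlier |  |
| flask | 0.130 M | 1.0 mM |  | 50 min |

- ochre (time / min: side product / %, target / %): 5.00: 21, 3; 10.0: 44, 5; 15.0: 62, 6; 30.0: 83, 6; 60.0: 91, 7
- blue (time / min: side product / %, target / %): 5.00: 18, 2; 10.0: 43, 4; 15.0: 54, 5; 30.0: 79, 12; 60.0: 86, 10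

(each reading ± 1.5 percentage points)

The ochre run was charged with 0.065 M of reagent, yet by 60.0 min it held 91.0 mM of side product, so side product took no reagent one for one, and I booked reagent against target. That balance put the reagent in the ochre run at about 58.0 mM at that time, 89.2% of its charge, so I let the charge stand for the reagent level.

But the late target readings stood higher in the blue run, which was charged with more reagent. Pooling the readings at 30.0 min and 60.0 min, I divided target by side product and then by the reagent charge, which gave 1.15 L mol⁻¹ for ochre and 1.36 L mol⁻¹ for blue. With a reading error of 1.5 percentage points, these are readings. Their mean, 1.25 L mol⁻¹, was my target-to-side-product ratio per unit of reagent, a selectivity factor, read at the catalyst and ligand charges of these runs.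

1. share of side product in side product plus target at 1.5 min
2. share of side product in side product plus target at 10 min
3. share of side product in side product plus target at 50 min

My reckoning for the flask was one over one plus factor times charge, 86.0% at each asked time. The forecast said 90%, 90% and 86%, holding that “This hints that excess reagent gives extra target at high conversion”. Mine stood below it at 1.5 min and 10 min and level with it at 50 min.

The flask gave 84.6%, 85.5% and 85.2%.

    open intermediate → side product (k = 0.440 min⁻¹)
    second catalyst + open intermediate ⇌ catalyst intermediate (K = 24.0 L mol⁻¹, k = 1200 L mol⁻¹ min⁻¹)
    starting material + free catalyst ⇌ free catalyst + open intermediate (K = 1.60, k = 21.0 L mol⁻¹ min⁻¹)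
    reagent + catalyst intermediate → second catalyst + target (k = 31.0 L mol⁻¹ min⁻¹)
    second catalyst + added ligand ⇌ idle complex, settled at all times (K = 940 L mol⁻¹)

The way back from catalyst intermediate returned open intermediate to the path towards side product: in the run with that way removed, the share at 50 min fell from 85.2% to 42.5%. In the flask, my 86.0% stood 0.80 points above the share at that time. The neighbour flask was charged with 0.052 M of reagent, for which the factor 1.25 L mol⁻¹ gave 93.9%, and that flask gave 93.4%.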